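**Plan**

1. Retrosynthetic cuts, in order: O1–C2 of the pyranone ring (key), the oxygen bridge of a C2–C3 oxirane (back to an E-alkene), the C2–C3 carbon–carbon bond (aldol condensation of an acetophenone with protocatechualdehyde), and the geranyl O–C bond.
2. Forward: rings A and B are bought as arenes. 2,4-Dihydroxyacetophenone is geranylated at O4, silylated at O2 (TBS) and condensed with 3,4-bis(TIPS-oxy)benzaldehyde to the E-chalcone.
3. A C2–C3 oxirane, a ring that is absent from the target, is then placed on the enone by catalytic asymmetric nucleophilic epoxidation; it stores both stereocentres.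
4. Ring C arises last: fluoride frees the 2'-phenol, which opens the oxirane at the benzylic carbon (6-endo); a final buffered desilylation frees the catechol.
5. Enabling feature: C2 is at once benzylic to the 3,4-dioxygenated ring B and β to the C4 ketone, and O1 sits on ring A ortho to that ketone, so the phenol reaches the activated oxirane carbon through a six-membered transition state.
6. Stereochemistry: the La–(S)-BINOL catalyst sets the (2R,3S)-oxirane; C3 is retained and C2 is inverted in the ring closure, which gives 2,3-trans (2R,3R).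

Key step: step 6

Assumption: the sense of induction of the La–BINOL epoxidation is taken to be that of parent chalcone ((S)-BINOL gives the (2R,3S)-epoxy ketone); geranyl = (2E)-3,7-dimethylocta-2,6-dien-1-yl, TBS = tert-butyldimethylsilyl, TIPS = triisopropylsilyl.

**Route**

Step 1
Reactants: 1 2,4-dihydroxyacetophenone; 2 geranyl bromide
Product: 3 1-[4-(geranyloxy)-2-hydroxyphenyl]ethan-1-one
Conditions: K2CO3 (1.2 equiv), acetone, reflux
Reagents that add atoms: none
Why: Williamson ether synthesis in which only the more acidic, non-chelated 4-OH (para to the acetyl group) is alkylated while the 2-OH stays hydrogen-bonded to the carbonyl, and SN2 at the primary allylic bromide keeps the E-alkene.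

Step 2
Reactants: 3 1-[4-(geranyloxy)-2-hydroxyphenyl]ethan-1-one
Product: 4 1-[2-(tert-butyldimethylsilyloxy)-4-(geranyloxy)phenyl]ethan-1-one
Conditions: TBSCl, imidazole, DMAP (cat.), DMF, rt
Reagents that add atoms: tert-butyldimethylsilyl chloride, CC(C)(C)[Si](C)(C)Cl
Why: O-silylation of a phenol (silyl ether protection), which puts the most fluoride-labile group of the route on the oxygen that will later close the ring.

Step 3
Reactants: 5 3,4-dihydroxybenzaldehyde
Product: 6 3,4-bis(triisopropylsilyloxy)benzaldehyde
Conditions: TIPSCl (2.4 equiv), imidazole, DMF, rt → 40 °C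
Reagents that add atoms: triisopropylsilyl chloride, CC(C)[Si](Cl)(C(C)C)C(C)C
Why: Double O-silylation of the catechol with the bulkier TIPS group, which should outlast TBS in step 6 and still leave with buffered fluoride in step 7, without acid, strong base or hydrogenation that would endanger the geranyl ether.

Step 4
Reactants: 4 1-[2-(tert-butyldimethylsilyloxy)-4-(geranyloxy)phenyl]ethan-1-one; 6 3,4-bis(triisopropylsilyloxy)benzaldehyde
Product: 9 (E)-3-[3,4-bis(triisopropylsilyloxy)phenyl]-1-[2-(tert-butyldimethylsilyloxy)-4-(geranyloxy)phenyl]prop-2-en-1-one, via aldol adduct 7 (not isolated), via β-mesylate 8 (not isolated)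
Conditions: LiHMDS, THF, −78 °C; then 6, −78 °C; then MsCl, Et3N, −78 °C → rt
Reagents that add atoms: none
Why: Directed aldol addition of the kinetic lithium enolate followed by in situ mesylation and E1cB elimination, a hydroxide-free equivalent of the Claisen–Schmidt condensation that should spare the aryl silyl ethers and give the conjugated E-enone as the thermodynamically preferred alkene.

Step 5
Reactants: 9 (E)-3-[3,4-bis(triisopropylsilyloxy)phenyl]-1-[2-(tert-butyldimethylsilyloxy)-4-(geranyloxy)phenyl]prop-2-en-1-one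
Product: 10 [2-(tert-butyldimethylsilyloxy)-4-(geranyloxy)phenyl][(2R,3S)-3-[3,4-bis(triisopropylsilyloxy)phenyl]oxiran-2-yl]methanone
Conditions: La(O-iPr)3/(S)-BINOL/Ph3As=O (1:1:1, 10 mol %), TBHP (1.5 equiv, in decane), 4 Å MS, THF, rt
Reagents that add atoms: tert-butyl hydroperoxide, CC(C)(C)OO
Why: Catalytic asymmetric nucleophilic (Weitz–Scheffer-type) epoxidation in which the chiral lanthanum BINOLate delivers tert-butylperoxide to one face of the enone β-carbon and the enolate closes stereospecifically to the trans-oxirane, so both stereocentres are set by the catalyst while the electron-rich geranyl alkenes, inert to nucleophilic peroxide, are left alone.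

Step 6
Reactants: 10 [2-(tert-butyldimethylsilyloxy)-4-(geranyloxy)phenyl][(2R,3S)-3-[3,4-bis(triisopropylsilyloxy)phenyl]oxiran-2-yl]methanone
Product: 12 (2R,3R)-2-[3,4-bis(triisopropylsilyloxy)phenyl]-7-(geranyloxy)-3-hydroxy-2,3-dihydro-4H-chromen-4-one, via 2'-hydroxy epoxy ketone 11 (not isolated)
Conditions: TBAF (1.1 equiv), AcOH (1.1 equiv), THF, −20 °C → rt; pH 7 buffer
Reagents that add atoms: none
Why: Fluoride should remove the one activated silyl group (the TBS ether of the phenol ortho to the C4 carbonyl, whose phenoxide is the best leaving group on silicon), and the liberated phenol oxygen, held next to the oxirane by the planar aryl ketone, attacks the benzylic oxirane carbon anti to its C–O bond in an SN2 epoxide opening, the oxirane oxygen becoming the C3 hydroxyl. The closest known reaction type is the base-induced cyclization of 2'-hydroxychalcone epoxides to trans-3-hydroxyflavanones (the ring-closing event of Algar–Flynn–Oyamada chemistry), here triggered by desilylation as in the fluoride-induced closure of 2'-silyloxychalcones to flavanones. The pyranone ring closes in the 6-endo-tet mode, with both oxirane carbons inside the new ring. C2 is set by inversion of the (S)-configured benzylic oxirane carbon and C3 keeps the configuration installed in step 5, so the anti opening of the trans-oxirane should deliver the 2,3-trans (2R,3R) product. The step needs 6-endo attack at C2 instead of 5-exo attack at C3 (the aurone pathway) and cleavage of TBS before TIPS; the first is secured by the benzylic, donor-substituted character of C2, by the deactivation of the carbon α to the ketone and by the absence of a substituent at C5 that would twist the ketone out of plane, the second by the smaller silyl group on the more acidic carbonyl-conjugated phenol and by one equivalent of fluoride at low temperature. Acetic acid keeps the medium near neutral, so the C3 alkoxide is protonated at once and neither epimerization α to the ketone nor isomerization of the epoxy ketone should compete.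

Step 7
Reactants: 12 (2R,3R)-2-[3,4-bis(triisopropylsilyloxy)phenyl]-7-(geranyloxy)-3-hydroxy-2,3-dihydro-4H-chromen-4-one
Product: 13 (2R,3R)-2-(3,4-dihydroxyphenyl)-7-(geranyloxy)-3-hydroxy-2,3-dihydro-4H-chromen-4-one
Conditions: TBAF (2.5 equiv), AcOH (2.5 equiv), degassed THF, 0 °C → rt
Reagents that add atoms: none
Why: Fluoride-mediated desilylation of the two aryl TIPS ethers under acetic acid buffering, conditions that should touch neither the acid-sensitive geranyl aryl ether nor the base-sensitive C2/C3 centres of the dihydroflavonol, which therefore keep the configuration set before.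

**Compound list**

1 | 2,4-dihydroxyacetophenone | CC(=O)c1ccc(O)cc1O | starting material
2 | geranyl bromide, (2E)-1-bromo-3,7-dimethylocta-2,6-diene | CC(C)=CCC/C(C)=C/CBr | starting material
3 | 1-[4-(geranyloxy)-2-hydroxyphenyl]ethan-1-one | CC(C)=CCC/C(C)=C/COc1ccc(C(C)=O)c(O)c1 | intermediate
4 | 1-[2-(tert-butyldimethylsilyloxy)-4-(geranyloxy)phenyl]ethan-1-one | CC(C)=CCC/C(C)=C/COc1ccc(C(C)=O)c(O[Si](C)(C)C(C)(C)C)c1 | intermediate
5 | 3,4-dihydroxybenzaldehyde | O=Cc1ccc(O)c(O)c1 | starting material
6 | 3,4-bis(triisopropylsilyloxy)benzaldehyde | O=Cc1ccc(O[Si](C(C)C)(C(C)C)C(C)C)c(O[Si](C(C)C)(C(C)C)C(C)C)c1 | intermediate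
7 | aldol adduct, 3-[3,4-bis(triisopropylsilyloxy)phenyl]-1-[2-(tert-butyldimethylsilyloxy)-4-(geranyloxy)phenyl]-3-hydroxypropan-1-one (racemic; present in step 4 as its lithium alkoxide) | CC(C)=CCC/C(C)=C/COc1ccc(C(=O)CC(O)c2ccc(O[Si](C(C)C)(C(C)C)C(C)C)c(O[Si](C(C)C)(C(C)C)C(C)C)c2)c(O[Si](C)(C)C(C)(C)C)c1 | intermediate
8 | β-mesylate, the 3-methanesulfonate of 7 (racemic) | CC(C)=CCC/C(C)=C/COc1ccc(C(=O)CC(OS(C)(=O)=O)c2ccc(O[Si](C(C)C)(C(C)C)C(C)C)c(O[Si](C(C)C)(C(C)C)C(C)C)c2)c(O[Si](C)(C)C(C)(C)C)c1 | intermediate
9 | (E)-3-[3,4-bis(triisopropylsilyloxy)phenyl]-1-[2-(tert-butyldimethylsilyloxy)-4-(geranyloxy)phenyl]prop-2-en-1-one | CC(C)=CCC/C(C)=C/COc1ccc(C(=O)/C=C/c2ccc(O[Si](C(C)C)(C(C)C)C(C)C)c(O[Si](C(C)C)(C(C)C)C(C)C)c2)c(O[Si](C)(C)C(C)(C)C)c1 | intermediate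
10 | [2-(tert-butyldimethylsilyloxy)-4-(geranyloxy)phenyl][(2R,3S)-3-[3,4-bis(triisopropylsilyloxy)phenyl]oxiran-2-yl]methanone (trans-oxirane) | CC(C)=CCC/C(C)=C/COc1ccc(C(=O)[C@@H]2O[C@H]2c3ccc(O[Si](C(C)C)(C(C)C)C(C)C)c(O[Si](C(C)C)(C(C)C)C(C)C)c3)c(O[Si](C)(C)C(C)(C)C)c1 | intermediate
11 | 2'-hydroxy epoxy ketone, [4-(geranyloxy)-2-hydroxyphenyl][(2R,3S)-3-[3,4-bis(triisopropylsilyloxy)phenyl]oxiran-2-yl]methanone | CC(C)=CCC/C(C)=C/COc1ccc(C(=O)[C@@H]2O[C@H]2c3ccc(O[Si](C(C)C)(C(C)C)C(C)C)c(O[Si](C(C)C)(C(C)C)C(C)C)c3)c(O)c1 | intermediate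
12 | (2R,3R)-2-[3,4-bis(triisopropylsilyloxy)phenyl]-7-(geranyloxy)-3-hydroxy-2,3-dihydro-4H-chromen-4-one (2,3-trans) | CC(C)=CCC/C(C)=C/COc1ccc2c(c1)O[C@H](c1ccc(O[Si](C(C)C)(C(C)C)C(C)C)c(O[Si](C(C)C)(C(C)C)C(C)C)c1)[C@@H](O)C2=O | intermediate
13 | (2R,3R)-2-(3,4-dihydroxyphenyl)-7-(geranyloxy)-3-hydroxy-2,3-dihydro-4H-chromen-4-one (CNP0508026.1) | CC(C)=CCC/C(C)=C/COc1ccc2c(c1)O[C@H](c1ccc(O)c(O)c1)[C@@H](O)C2=O | target

**Totals and risks**

Total step count: 7. Longest linear sequence: 6 steps (steps 1, 2, 4, 5, 6, 7); step 3 prepares the second fragment.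

Steps most likely to fail:

Step 6 (key step). What may go wrong: the freed phenoxide attacks the oxirane carbon α to the ketone (5-exo, leading into the aurone manifold), the epoxy ketone isomerizes before it cyclizes, or fluoride does not discriminate cleanly between the TBS and the TIPS ethers. Fallback: setting out from 10, the O1–C2 bond is made by thiophilic activation instead of epoxide opening by the phenol. The oxirane is first opened at the benzylic carbon with benzyl mercaptan (BnSH, LiClO4, MeCN, rt) to the α-hydroxy β-benzylsulfanyl ketone F1, in which the carbinol centre is untouched and the sulfur-bearing carbon may be a mixture. The TBS ether is then removed (TBAF/AcOH, THF, −20 °C) to give the phenol F2, and the C–S bond is ionized with AgBF4 (2,6-di-tert-butyl-4-methylpyridine, CH2Cl2, 0 °C). The benzylic cation, stabilized by the para-silyloxy group, should be captured by the phenol in a six-membered ring, the existing carbinol centre directing the aryl group trans to the hydroxyl, so that the sequence comes back to the route at 12.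

Step 5. What may go wrong: poor facial selectivity because the ortho-silyloxy group twists the aryl ketone away from the geometry the lanthanide catalyst recognizes, or slow turnover with loss of the 2'-O-TBS group to lanthanum alkoxide and hydroperoxide. Fallback: setting out from 9, oxygen delivery is made hydroxyl-directed instead of conjugate. Luche reduction (NaBH4, CeCl3·7H2O, MeOH/THF, −40 °C) gives the racemic allylic alcohol F3. A Sharpless kinetic-resolution epoxidation (Ti(O-iPr)4, L-(+)-diisopropyl tartrate, TBHP 0.6 equiv, 4 Å MS, CH2Cl2, −20 °C) should convert only the fast-reacting enantiomer into the erythro epoxy alcohol F4, whose oxirane has the required configuration; the geranyl alkenes carry no directing hydroxyl and should stay untouched. Dess–Martin oxidation (NaHCO3, CH2Cl2, 0 °C) of the epoxy alcohol F4 comes back to the route at 10; at most half of the material can be used.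

Step 4. What may go wrong: migration of the 2'-silyl group from the phenol oxygen to the enolate oxygen, or retro-aldol cleavage of the lithium aldolate on warming before it is mesylated. Fallback: setting out from 4, the nucleophile is made without a metal enolate. Soft enolization (TMSOTf, Et3N, CH2Cl2, 0 °C) gives the trimethylsilyl enol ether F5; a Mukaiyama aldol addition to aldehyde 6 (BF3·OEt2, CH2Cl2, −78 °C) gives the aldol adduct 7, now isolated; and a separate dehydration (MsCl, Et3N, CH2Cl2, 0 °C → rt, through mesylate 8) comes back to the route at 9.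

**Further compounds**

F1 | step 6 | (2S)-3-(benzylsulfanyl)-3-[3,4-bis(triisopropylsilyloxy)phenyl]-1-[2-(tert-butyldimethylsilyloxy)-4-(geranyloxy)phenyl]-2-hydroxypropan-1-one (mixture at C3) | CC(C)=CCC/C(C)=C/COc1ccc(C(=O)[C@H](O)C(SCc2ccccc2)c3ccc(O[Si](C(C)C)(C(C)C)C(C)C)c(O[Si](C(C)C)(C(C)C)C(C)C)c3)c(O[Si](C)(C)C(C)(C)C)c1
F2 | step 6 | (2S)-3-(benzylsulfanyl)-3-[3,4-bis(triisopropylsilyloxy)phenyl]-1-[4-(geranyloxy)-2-hydroxyphenyl]-2-hydroxypropan-1-one (mixture at C3) | CC(C)=CCC/C(C)=C/COc1ccc(C(=O)[C@H](O)C(SCc2ccccc2)c3ccc(O[Si](C(C)C)(C(C)C)C(C)C)c(O[Si](C(C)C)(C(C)C)C(C)C)c3)c(O)c1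
F3 | step 5 | (E)-3-[3,4-bis(triisopropylsilyloxy)phenyl]-1-[2-(tert-butyldimethylsilyloxy)-4-(geranyloxy)phenyl]prop-2-en-1-ol (racemic) | CC(C)=CCC/C(C)=C/COc1ccc(C(O)/C=C/c2ccc(O[Si](C(C)C)(C(C)C)C(C)C)c(O[Si](C(C)C)(C(C)C)C(C)C)c2)c(O[Si](C)(C)C(C)(C)C)c1
F4 | step 5 | (S)-[2-(tert-butyldimethylsilyloxy)-4-(geranyloxy)phenyl][(2S,3S)-3-[3,4-bis(triisopropylsilyloxy)phenyl]oxiran-2-yl]methanol (erythro) | CC(C)=CCC/C(C)=C/COc1ccc([C@H](O)[C@@H]2O[C@H]2c3ccc(O[Si](C(C)C)(C(C)C)C(C)C)c(O[Si](C(C)C)(C(C)C)C(C)C)c3)c(O[Si](C)(C)C(C)(C)C)c1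
F5 | step 4 | tert-butyl{5-(geranyloxy)-2-[1-(trimethylsilyloxy)ethenyl]phenoxy}dimethylsilane (trimethylsilyl enol ether of 4) | CC(C)=CCC/C(C)=C/COc1ccc(C(=C)O[Si](C)(C)C)c(O[Si](C)(C)C(C)(C)C)c1
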